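The route rests on cutting the right-hand central ring (ring C) into a four-carbon cyclobutenone and a two-carbon ynol ether. One thermal cyclobutenone–siloxyalkyne benzannulation forms C6′–C1′, C2′–C3′ and C6′–C5′ and closes ring C as a phenol. It exploits the fixed contiguous order C6′(OH), C1′(acyl carbon), C2′(O), C3′(bridging CH2), C4′(OMe), C5′(H) around ring C, which connectivity alone then dictates. The precursor is a 3-methoxycyclobut-2-enone whose C2 methylene already carries the complete perbenzylated left benzophenone (rings A and B); its partner is a triisopropylsilyl ynol ether holding ring D on a racemic O-silyl carbinol carbon, oxidised to the ketone afterwards.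

Key step: step 19

Labels: ring A = left central ring (C1 acyl carbon, C2/C6 oxygens, C3 bridging CH2, C4 OMe); ring B = the 2,4-dioxygenated 6-methylphenyl ring on the left ketone; ring C = right central ring (C1′–C6′); ring D = the 4-oxygenated 2-methoxy-6-methylphenyl ring on the right ketone. ArCH2 = 2,4-bis(benzyloxy)-3-[2,4-bis(benzyloxy)-6-methylbenzoyl]-6-methoxybenzyl (rings A and B, perbenzylated); Ar′ = 4-(benzyloxy)-2-methoxy-6-methylphenyl (ring D).

Assumption: the carbinol carbon that becomes the right-hand ketone is carried as the racemate from step 16 on (diastereomer mixture in 32), since step 21 removes it and the target has no stereocentre.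

Design choices for the precursor:
- The future bridging carbon is put on ring A by formylating the symmetric free diphenol 8, where only ring A is phenolic and C3 = C5, so no regiochemical question arises.
- The left ketone is kept as a ketone because four ortho substituents shield it from the acetylide of step 11.
- The labile bromide 13 is used at once.
- Methanol is the solvent in step 13, so any exchange at the vinylogous ester is degenerate.
- The ynol ether is made by acetylide oxidation, three steps from aldehyde 25.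

Step 1
Reactants: 1 5-methoxyresorcinol
Product: 2 1-methoxy-3,5-bis(methoxymethoxy)benzene
Conditions: MOMCl, i-Pr2NEt, CH2Cl2, 0 °C → rt
Reagents that add atoms: chloromethyl methyl ether, COCCl
Why: Williamson-type O-alkylation of both phenols; the two MOM ethers are chosen because they steer the lithiation of step 3 to the carbon between them.

Step 2
Reactants: 3 2,4-dihydroxy-6-methylbenzaldehyde
Product: 4 2,4-bis(benzyloxy)-6-methylbenzaldehyde
Conditions: BnBr, K2CO3, DMF, 60 °C
Reagents that add atoms: benzyl bromide, BrCc1ccccc1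
Why: Double Williamson etherification, the hydrogen-bonded 2-OH reacting on warming with excess halide.

Step 3
Reactants: 2 1-methoxy-3,5-bis(methoxymethoxy)benzene; 4 2,4-bis(benzyloxy)-6-methylbenzaldehyde
Product: 6 [2,4-bis(benzyloxy)-6-methylphenyl][4-methoxy-2,6-bis(methoxymethoxy)phenyl]methanol (racemic), via aryllithium 5 (not isolated)
Conditions: n-BuLi, TMEDA, THF, 0 °C; then 4, −78 → 0 °C; aq. NH4Cl
Reagents that add atoms: none
Why: Directed ortho-metalation lithiates the carbon flanked by two OMOM groups in preference to those next to OMe, and the aryllithium adds 1,2 to the aldehyde; the new carbinol centre is racemic and disappears in step 4.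

Step 4
Reactants: 6 [2,4-bis(benzyloxy)-6-methylphenyl][4-methoxy-2,6-bis(methoxymethoxy)phenyl]methanol
Product: 7 [2,4-bis(benzyloxy)-6-methylphenyl][4-methoxy-2,6-bis(methoxymethoxy)phenyl]methanone
Conditions: Dess–Martin periodinane, CH2Cl2, rt
Reagents that add atoms: none
Why: Dess–Martin oxidation copes with hindered secondary diaryl carbinols and leaves MOM and benzyl ethers untouched.

Step 5
Reactants: 7 [2,4-bis(benzyloxy)-6-methylphenyl][4-methoxy-2,6-bis(methoxymethoxy)phenyl]methanone
Product: 8 [2,4-bis(benzyloxy)-6-methylphenyl](2,6-dihydroxy-4-methoxyphenyl)methanone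
Conditions: HCl (2 M aq.), MeOH, 50 °C
Reagents that add atoms: none
Why: Acid-catalysed acetal exchange removes both MOM groups, while benzyl ethers and the diaryl ketone are inert to dilute HCl in methanol.

Step 6
Reactants: 8 [2,4-bis(benzyloxy)-6-methylphenyl](2,6-dihydroxy-4-methoxyphenyl)methanone
Product: 10 3-[2,4-bis(benzyloxy)-6-methylbenzoyl]-2,4-dihydroxy-6-methoxybenzaldehyde, via iminium chloride 9 (not isolated)
Conditions: POCl3, DMF, MeCN, 0 °C → rt; then H2O, 50 °C
Reagents that add atoms: N,N-dimethylformamide, CN(C)C=O; water, O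
Why: Vilsmeier–Haack formylation attacks only the free resorcinol ring A, whose C3 and C5 are equivalent, and the first formyl group deactivates the ring against a second attack.

Step 7
Reactants: 10 3-[2,4-bis(benzyloxy)-6-methylbenzoyl]-2,4-dihydroxy-6-methoxybenzaldehyde
Product: 11 2,4-bis(benzyloxy)-3-[2,4-bis(benzyloxy)-6-methylbenzoyl]-6-methoxybenzaldehyde
Conditions: BnBr, K2CO3, Bu4NI (cat.), DMF, 60 °C
Reagents that add atoms: benzyl bromide, BrCc1ccccc1
Why: Williamson etherification of the two chelated phenols with excess benzyl bromide in warm DMF, no other acidic site being present.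

Step 8
Reactants: 11 2,4-bis(benzyloxy)-3-[2,4-bis(benzyloxy)-6-methylbenzoyl]-6-methoxybenzaldehyde
Product: 12 [2,4-bis(benzyloxy)-6-methylphenyl][2,6-bis(benzyloxy)-3-(hydroxymethyl)-4-methoxyphenyl]methanone
Conditions: NaBH4, THF–MeOH, 0 °C
Reagents that add atoms: none
Why: Chemoselective borohydride reduction of the aldehyde, the ketone being protected by its four ortho substituents.

Step 9
Reactants: 12 [2,4-bis(benzyloxy)-6-methylphenyl][2,6-bis(benzyloxy)-3-(hydroxymethyl)-4-methoxyphenyl]methanone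
Product: 13 [2,4-bis(benzyloxy)-6-methylphenyl][2,6-bis(benzyloxy)-3-(bromomethyl)-4-methoxyphenyl]methanone
Conditions: PBr3, pyridine (cat.), Et2O, 0 °C; used crude at once
Reagents that add atoms: phosphorus tribromide, BrP(Br)Br
Why: Standard conversion of a benzylic alcohol into the bromide via its phosphite ester; the electron-rich bromide is not chromatographed but carried straight into step 11.

Step 10
Reactants: 14 trichloroethylene
Product: 16 (E)-1,2-dichloro-1-methoxyethene, via dichloroacetylene 15 (not isolated)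
Conditions: KH, MeOH, THF, 0 °C; then 14, −50 °C → rt
Reagents that add atoms: methanol, CO
Why: Base-induced loss of HCl gives dichloroacetylene only transiently in cold dilute solution and methoxide adds anti across it (nucleophilic addition to a haloalkyne); either alkene isomer would serve in step 11.

Step 11
Reactants: 13 [2,4-bis(benzyloxy)-6-methylphenyl][2,6-bis(benzyloxy)-3-(bromomethyl)-4-methoxyphenyl]methanone; 16 (E)-1,2-dichloro-1-methoxyethene
Product: 19 [2,4-bis(benzyloxy)-6-methylphenyl][2,6-bis(benzyloxy)-4-methoxy-3-(3-methoxyprop-2-yn-1-yl)phenyl]methanone, via chloromethoxyacetylene 17 (not isolated), via lithium methoxyacetylide 18 (not isolated)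
Conditions: 16, n-BuLi (2 equiv), THF, −78 → −40 °C; then 13, DMPU, −78 → 0 °C
Reagents that add atoms: none
Why: Elimination followed by chlorine–lithium exchange gives the alkoxyacetylide, which is alkylated by the highly reactive benzylic bromide in an SN2 reaction faster than it can add to the shielded ketone.

Step 12
Reactants: 19 [2,4-bis(benzyloxy)-6-methylphenyl][2,6-bis(benzyloxy)-4-methoxy-3-(3-methoxyprop-2-yn-1-yl)phenyl]methanone; 20 trichloroacetyl chloride
Product: 22 2-(ArCH2)-4,4-dichloro-3-methoxycyclobut-2-en-1-one, via dichloroketene 21 (not isolated)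
Conditions: Zn(Cu), Et2O–DME, rt, slow addition of 20
Reagents that add atoms: none
Why: Ketene–alkyne [2+2] cycloaddition in which the ketene carbonyl carbon bonds to the ynol ether carbon remote from OMe, fixing the 2-arylmethyl-3-methoxy pattern; DME ties up the zinc dichloride.

Step 13
Reactants: 22 2-(ArCH2)-4,4-dichloro-3-methoxycyclobut-2-en-1-one
Product: 23 2-(ArCH2)-3-methoxycyclobut-2-en-1-one
Conditions: Zn, AcOH, TMEDA, MeOH, 0 °C → rt
Reagents that add atoms: none
Why: Zinc reduction of the α,α-dichloro ketone removes both chlorines under buffered conditions that spare the vinylogous ester, the benzyl ethers and the hindered ketone.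

Step 14
Reactants: 3 2,4-dihydroxy-6-methylbenzaldehyde
Product: 24 4-(benzyloxy)-2-hydroxy-6-methylbenzaldehyde
Conditions: BnBr (1.05 equiv), NaHCO3, KI (cat.), MeCN, 60 °C
Reagents that add atoms: benzyl bromide, BrCc1ccccc1
Why: Regioselective Williamson etherification, since the 4-OH is the more acidic phenol and is not hydrogen-bonded to the aldehyde.

Step 15
Reactants: 24 4-(benzyloxy)-2-hydroxy-6-methylbenzaldehyde
Product: 25 4-(benzyloxy)-2-methoxy-6-methylbenzaldehyde
Conditions: MeI, K2CO3, DMF, rt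
Reagents that add atoms: iodomethane, CI
Why: Williamson methylation of the remaining chelated phenol.

Step 16
Reactants: 25 4-(benzyloxy)-2-methoxy-6-methylbenzaldehyde
Product: 26 1-[4-(benzyloxy)-2-methoxy-6-methylphenyl]prop-2-yn-1-ol (racemic)
Conditions: HC≡CMgBr, THF, 0 °C → rt; aq. NH4Cl
Reagents that add atoms: ethynylmagnesium bromide, C#C[Mg]Br
Why: Grignard 1,2-addition to the aldehyde; the carbinol centre forms racemic and is left uncontrolled because step 21 oxidises it.

Step 17
Reactants: 26 1-[4-(benzyloxy)-2-methoxy-6-methylphenyl]prop-2-yn-1-ol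
Product: 27 {1-[4-(benzyloxy)-2-methoxy-6-methylphenyl]prop-2-yn-1-yl}oxy(tert-butyl)dimethylsilane (racemic)
Conditions: TBSCl, imidazole, DMF, rt
Reagents that add atoms: tert-butyldimethylsilyl chloride, CC(C)(C)[Si](C)(C)Cl
Why: Imidazole-promoted silylation of a secondary propargylic alcohol.

Step 18
Reactants: 27 {1-[4-(benzyloxy)-2-methoxy-6-methylphenyl]prop-2-yn-1-yl}oxy(tert-butyl)dimethylsilane
Product: 30 Ar′CH(OTBS)–C≡C–OSi(i-Pr)3 (racemic), via lithium acetylide 28 (not isolated), via lithium ynolate 29 (not isolated)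
Conditions: LiN(SiMe3)2, THF, −78 °C; t-BuOOLi (from t-BuOOH and LiN(SiMe3)2), −78 → 0 °C; TIPSOTf, −78 °C → rt
Reagents that add atoms: tert-butyl hydroperoxide, CC(C)(C)OO; triisopropylsilyl trifluoromethanesulfonate, CC(C)[Si](C(C)C)(C(C)C)OS(=O)(=O)C(F)(F)F
Why: Electrophilic oxygenation of the lithium acetylide by lithium tert-butyl peroxide gives the ynolate, which the hard, bulky silyl triflate traps on oxygen (ynolate O-silylation).

Step 19
Reactants: 23 2-(ArCH2)-3-methoxycyclobut-2-en-1-one; 30 Ar′CH(OTBS)–C≡C–OSi(i-Pr)3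
Product: 35 2-[Ar′CH(OTBS)]-4-(ArCH2)-5-methoxy-3-(triisopropylsilyloxy)phenol (racemic), via vinylketene 31 (not isolated), via vinylcyclobutenone 32 (not isolated), via dienylketene 33 (not isolated), via cyclohexadienone 34 (not isolated)
Conditions: 30 (1.5 equiv), toluene, 110 °C, sealed tube, argon
Reagents that add atoms: none
Why: Heating opens cyclobutenone 23 by 4π electrocyclic ring opening to vinylketene 31, which adds [2+2] to the siloxyalkyne to give 32; this opens again to dienylketene 33, whose 6π electrocyclisation gives dienone 34, and tautomerisation delivers phenol 35. The closest known reaction is the Danheiser benzannulation of cyclobutenones with substituted siloxyalkynes to resorcinol monosilyl ethers; pairing a 3-alkoxycyclobutenone with so hindered an alkyne is the untested element. Ring C is closed as a six-membered ring by thermal disrotatory 6π electrocyclisation of the dienylketene, followed by enolisation. No lasting stereocentre is created: the quaternary carbon of 32 is lost on ring opening and the carbinol centre is carried through unchanged as the racemate. The selectivity needed is the regiochemistry of the ketene–alkyne [2+2], which the siloxy group secures by making the carbinol-bearing alkyne carbon the nucleophile that attacks the ketene carbonyl carbon, so that C2′ (OSi) ends next to C3′ and C6′ (OH) next to C5′. Acylation of ring A by the ketene is blocked because both positions ortho to the methylene are substituted, and the excess of alkyne should outpace ketene dimerisation.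

Step 20
Reactants: 35 2-[Ar′CH(OTBS)]-4-(ArCH2)-5-methoxy-3-(triisopropylsilyloxy)phenol
Product: 36 2-[Ar′CH(OH)]-4-(ArCH2)-5-methoxybenzene-1,3-diol (racemic)
Conditions: Bu4NF, THF, 0 °C → rt; AcOH quench
Reagents that add atoms: none
Why: Fluoride-mediated desilylation cleaves the aryl silyl ether quickly and the hindered benzhydryl silyl ether more slowly; if the phenoxide expels silanolate to an o-quinone methide, water adds back on work-up to the same carbinol.

Step 21
Reactants: 36 2-[Ar′CH(OH)]-4-(ArCH2)-5-methoxybenzene-1,3-diol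
Product: 37 [4-(benzyloxy)-2-methoxy-6-methylphenyl][3-(ArCH2)-2,6-dihydroxy-4-methoxyphenyl]methanone
Conditions: MnO2 (activated), CH2Cl2, rt
Reagents that add atoms: none
Why: Heterogeneous MnO2 oxidation of a doubly benzylic o-hydroxy carbinol under neutral conditions spares the bridging CH2 and the benzyl ethers and gives a ketone stabilised by two hydrogen bonds.

Step 22
Reactants: 37 [4-(benzyloxy)-2-methoxy-6-methylphenyl][3-(ArCH2)-2,6-dihydroxy-4-methoxyphenyl]methanone
Product: 38 CNP0596095.0 (target)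
Conditions: H2 (1 atm), 10% Pd/C, EtOAc–MeOH, rt
Reagents that add atoms: none
Why: Catalytic hydrogenolysis removes the five benzyl ethers under neutral conditions, under which the hindered, hydrogen-bonded diaryl ketones and the diarylmethane bridge should not be reduced.

Compound list
1 | 5-methoxyresorcinol (5-methoxybenzene-1,3-diol) | COc1cc(O)cc(O)c1 | starting material
2 | 1-methoxy-3,5-bis(methoxymethoxy)benzene | COCOc1cc(OC)cc(OCOC)c1 | intermediate
3 | 2,4-dihydroxy-6-methylbenzaldehyde | Cc1cc(O)cc(O)c1C=O | starting material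
4 | 2,4-bis(benzyloxy)-6-methylbenzaldehyde | Cc1cc(OCc2ccccc2)cc(OCc2ccccc2)c1C=O | intermediate
5 | [4-methoxy-2,6-bis(methoxymethoxy)phenyl]lithium | [Li]c1c(OCOC)cc(OC)cc1OCOC | intermediate (not isolated)
6 | [2,4-bis(benzyloxy)-6-methylphenyl][4-methoxy-2,6-bis(methoxymethoxy)phenyl]methanol, racemic | COCOc1cc(OC)cc(OCOC)c1C(O)c1c(C)cc(OCc2ccccc2)cc1OCc1ccccc1 | intermediate
7 | [2,4-bis(benzyloxy)-6-methylphenyl][4-methoxy-2,6-bis(methoxymethoxy)phenyl]methanone | COCOc1cc(OC)cc(OCOC)c1C(=O)c1c(C)cc(OCc2ccccc2)cc1OCc1ccccc1 | intermediate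
8 | [2,4-bis(benzyloxy)-6-methylphenyl](2,6-dihydroxy-4-methoxyphenyl)methanone | COc1cc(O)c(C(=O)c2c(C)cc(OCc3ccccc3)cc2OCc2ccccc2)c(O)c1 | intermediate
9 | N-{3-[2,4-bis(benzyloxy)-6-methylbenzoyl]-2,4-dihydroxy-6-methoxybenzylidene}-N-methylmethanaminium chloride | C[N+](C)=Cc1c(OC)cc(O)c(C(=O)c2c(C)cc(OCc3ccccc3)cc2OCc2ccccc2)c1O.[Cl-] | intermediate (not isolated)
10 | 3-[2,4-bis(benzyloxy)-6-methylbenzoyl]-2,4-dihydroxy-6-methoxybenzaldehyde | O=Cc1c(OC)cc(O)c(C(=O)c2c(C)cc(OCc3ccccc3)cc2OCc2ccccc2)c1O | intermediate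
11 | 2,4-bis(benzyloxy)-3-[2,4-bis(benzyloxy)-6-methylbenzoyl]-6-methoxybenzaldehyde | O=Cc1c(OC)cc(OCc2ccccc2)c(C(=O)c2c(C)cc(OCc3ccccc3)cc2OCc2ccccc2)c1OCc1ccccc1 | intermediate
12 | [2,4-bis(benzyloxy)-6-methylphenyl][2,6-bis(benzyloxy)-3-(hydroxymethyl)-4-methoxyphenyl]methanone (ArCH2OH) | OCc1c(OC)cc(OCc2ccccc2)c(C(=O)c2c(C)cc(OCc3ccccc3)cc2OCc2ccccc2)c1OCc1ccccc1 | intermediate
13 | [2,4-bis(benzyloxy)-6-methylphenyl][2,6-bis(benzyloxy)-3-(bromomethyl)-4-methoxyphenyl]methanone (ArCH2Br) | BrCc1c(OC)cc(OCc2ccccc2)c(C(=O)c2c(C)cc(OCc3ccccc3)cc2OCc2ccccc2)c1OCc1ccccc1 | intermediate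
14 | trichloroethylene | ClC=C(Cl)Cl | starting material
15 | dichloroacetylene | ClC#CCl | intermediate (not isolated)
16 | (E)-1,2-dichloro-1-methoxyethene | CO/C(Cl)=C\Cl | intermediate
17 | 1-chloro-2-methoxyethyne | COC#CCl | intermediate (not isolated)
18 | lithium methoxyacetylide | [Li]C#COC | intermediate (not isolated)
19 | [2,4-bis(benzyloxy)-6-methylphenyl][2,6-bis(benzyloxy)-4-methoxy-3-(3-methoxyprop-2-yn-1-yl)phenyl]methanone (ArCH2–C≡C–OMe) | COC#CCc1c(OC)cc(OCc2ccccc2)c(C(=O)c2c(C)cc(OCc3ccccc3)cc2OCc2ccccc2)c1OCc1ccccc1 | intermediate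
20 | trichloroacetyl chloride | O=C(Cl)C(Cl)(Cl)Cl | starting material
21 | dichloroketene | O=C=C(Cl)Cl | intermediate (not isolated)
22 | 2-(ArCH2)-4,4-dichloro-3-methoxycyclobut-2-en-1-one | COC1=C(Cc2c(OC)cc(OCc3ccccc3)c(C(=O)c3c(C)cc(OCc4ccccc4)cc3OCc3ccccc3)c2OCc2ccccc2)C(=O)C1(Cl)Cl | intermediate
23 | 2-(ArCH2)-3-methoxycyclobut-2-en-1-one | COC1=C(Cc2c(OC)cc(OCc3ccccc3)c(C(=O)c3c(C)cc(OCc4ccccc4)cc3OCc3ccccc3)c2OCc2ccccc2)C(=O)C1 | intermediate
24 | 4-(benzyloxy)-2-hydroxy-6-methylbenzaldehyde | Cc1cc(OCc2ccccc2)cc(O)c1C=O | intermediate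
25 | 4-(benzyloxy)-2-methoxy-6-methylbenzaldehyde | COc1cc(OCc2ccccc2)cc(C)c1C=O | intermediate
26 | 1-[4-(benzyloxy)-2-methoxy-6-methylphenyl]prop-2-yn-1-ol, racemic | C#CC(O)c1c(C)cc(OCc2ccccc2)cc1OC | intermediate
27 | {1-[4-(benzyloxy)-2-methoxy-6-methylphenyl]prop-2-yn-1-yl}oxy(tert-butyl)dimethylsilane, racemic | C#CC(O[Si](C)(C)C(C)(C)C)c1c(C)cc(OCc2ccccc2)cc1OC | intermediate
28 | lithium acetylide of 27, racemic | [Li]C#CC(O[Si](C)(C)C(C)(C)C)c1c(C)cc(OCc2ccccc2)cc1OC | intermediate (not isolated)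
29 | lithium ynolate Ar′CH(OTBS)–C≡C–OLi, racemic | [Li]OC#CC(O[Si](C)(C)C(C)(C)C)c1c(C)cc(OCc2ccccc2)cc1OC | intermediate (not isolated)
30 | triisopropylsilyl ynol ether Ar′CH(OTBS)–C≡C–OSi(i-Pr)3, racemic | CC(C)[Si](OC#CC(O[Si](C)(C)C(C)(C)C)c1c(C)cc(OCc2ccccc2)cc1OC)(C(C)C)C(C)C | intermediate
31 | 2-(ArCH2)-3-methoxybuta-1,3-dien-1-one (vinylketene) | C=C(OC)C(=C=O)Cc1c(OC)cc(OCc2ccccc2)c(C(=O)c2c(C)cc(OCc3ccccc3)cc2OCc2ccccc2)c1OCc1ccccc1 | intermediate (not isolated)
32 | 4-(ArCH2)-2-[Ar′CH(OTBS)]-4-(1-methoxyvinyl)-3-(triisopropylsilyloxy)cyclobut-2-en-1-one, diastereomer mixture | O=C1C(C(O[Si](C)(C)C(C)(C)C)c2c(C)cc(OCc3ccccc3)cc2OC)=C(O[Si](C(C)C)(C(C)C)C(C)C)C1(C(OC)=C)Cc1c(OC)cc(OCc2ccccc2)c(C(=O)c2c(C)cc(OCc3ccccc3)cc2OCc2ccccc2)c1OCc1ccccc1 | intermediate (not isolated)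
33 | 2-[Ar′CH(OTBS)]-4-(ArCH2)-5-methoxy-3-(triisopropylsilyloxy)hexa-1,3,5-trien-1-one, ketene and methoxyvinyl groups cis on the central double bond, racemic | O=C=C(C(O[Si](C)(C)C(C)(C)C)c1c(C)cc(OCc2ccccc2)cc1OC)/C(O[Si](C(C)C)(C(C)C)C(C)C)=C(Cc1c(OC)cc(OCc2ccccc2)c(C(=O)c2c(C)cc(OCc3ccccc3)cc2OCc2ccccc2)c1OCc1ccccc1)\C(OC)=C | intermediate (not isolated)
34 | 2-[Ar′CH(OTBS)]-4-(ArCH2)-5-methoxy-3-(triisopropylsilyloxy)cyclohexa-2,4-dien-1-one, racemic | O=C1CC(OC)=C(Cc2c(OC)cc(OCc3ccccc3)c(C(=O)c3c(C)cc(OCc4ccccc4)cc3OCc3ccccc3)c2OCc2ccccc2)C(O[Si](C(C)C)(C(C)C)C(C)C)=C1C(O[Si](C)(C)C(C)(C)C)c1c(C)cc(OCc2ccccc2)cc1OC | intermediate (not isolated)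
35 | 2-[Ar′CH(OTBS)]-4-(ArCH2)-5-methoxy-3-(triisopropylsilyloxy)phenol, racemic | Oc1cc(OC)c(Cc2c(OC)cc(OCc3ccccc3)c(C(=O)c3c(C)cc(OCc4ccccc4)cc3OCc3ccccc3)c2OCc2ccccc2)c(O[Si](C(C)C)(C(C)C)C(C)C)c1C(O[Si](C)(C)C(C)(C)C)c1c(C)cc(OCc2ccccc2)cc1OC | intermediate
36 | 2-[Ar′CH(OH)]-4-(ArCH2)-5-methoxybenzene-1,3-diol, racemic | Oc1cc(OC)c(Cc2c(OC)cc(OCc3ccccc3)c(C(=O)c3c(C)cc(OCc4ccccc4)cc3OCc3ccccc3)c2OCc2ccccc2)c(O)c1C(O)c1c(C)cc(OCc2ccccc2)cc1OC | intermediate
37 | [4-(benzyloxy)-2-methoxy-6-methylphenyl][3-(ArCH2)-2,6-dihydroxy-4-methoxyphenyl]methanone | Oc1cc(OC)c(Cc2c(OC)cc(OCc3ccccc3)c(C(=O)c3c(C)cc(OCc4ccccc4)cc3OCc3ccccc3)c2OCc2ccccc2)c(O)c1C(=O)c1c(C)cc(OCc2ccccc2)cc1OC | intermediate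
38 | CNP0596095.0: (2,4-dihydroxy-6-methylphenyl){2,6-dihydroxy-3-[2,4-dihydroxy-3-(4-hydroxy-2-methoxy-6-methylbenzoyl)-6-methoxybenzyl]-4-methoxyphenyl}methanone | COc1cc(O)c(C(=O)c2c(C)cc(O)cc2O)c(O)c1Cc1c(OC)cc(O)c(C(=O)c2c(C)cc(O)cc2OC)c1O | target

Total step count: 22. Longest linear sequence: 15 steps (steps 1, 3–9, 11–13, 19–22).

Steps most likely to fail

1. Step 19. The 3-methoxycyclobutenone may open too slowly, and the hindered, disubstituted vinylketene may dimerise or acylate the product phenol faster than it adds to the very bulky siloxyalkyne. Thermal loss of silanol from the o-hydroxybenzhydryl silyl ether of the product is a further drain. The fallback sets out from benzylic alcohol 12 (with 5 and 25, both already on the route) and comes back at 37. Aryllithium 5 is added to aldehyde 25 to give [4-(benzyloxy)-2-methoxy-6-methylphenyl][4-methoxy-2,6-bis(methoxymethoxy)phenyl]methanol F1 (racemic). Dess–Martin oxidation gives [4-(benzyloxy)-2-methoxy-6-methylphenyl][4-methoxy-2,6-bis(methoxymethoxy)phenyl]methanone F2. HCl in methanol then frees [4-(benzyloxy)-2-methoxy-6-methylphenyl](2,6-dihydroxy-4-methoxyphenyl)methanone F3, in which ring C is preformed and its C3′ and C5′ are equivalent. F3, used in excess, is C-benzylated by alcohol 12 with Sc(OTf)3 (cat.) in CH2Cl2–MeNO2 at 0 °C. This is a Friedel–Crafts alkylation of an acylphloroglucinol by a trialkoxybenzyl cation and should give 37 directly, after which step 22 follows.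

2. Step 11. Ionisation and self-condensation of the electron-rich benzylic bromide, or addition of the acetylide to the diaryl ketone, may outrun the SN2 alkylation. The fallback sets out from bromide 13 and comes back at 19. Lithium methoxyacetylide 18, generated from 16 as before, is quenched with Bu3SnCl to give tributyl(methoxyethynyl)stannane F4. F4 is coupled with 13 under Pd(PPh3)4 catalysis in THF at 50 °C (Stille coupling of a benzylic bromide with an alkynylstannane), so no basic organolithium meets the bromide or the ketone.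

3. Step 21. The oxidant may attack the free, electron-rich phenols (quinone formation, oxidative coupling), or o-quinone methide chemistry may compete with oxidation of the hindered carbinol. The fallback sets out from triol 36 and comes back at the target 38. Both phenols of 36 are benzylated with BnBr and K2CO3 in acetone at 50 °C, the hindered secondary carbinol staying free, to give 1,3-bis(benzyloxy)-2-[Ar′CH(OH)]-4-(ArCH2)-5-methoxybenzene F5 (racemic). Dess–Martin periodinane converts it into [4-(benzyloxy)-2-methoxy-6-methylphenyl][3-(ArCH2)-2,6-bis(benzyloxy)-4-methoxyphenyl]methanone F6. Hydrogenolysis (H2, 10% Pd/C, EtOAc–MeOH) removes all seven benzyl ethers to give 38.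

Further compounds
F1 | step 19 | [4-(benzyloxy)-2-methoxy-6-methylphenyl][4-methoxy-2,6-bis(methoxymethoxy)phenyl]methanol, racemic | COCOc1cc(OC)cc(OCOC)c1C(O)c1c(C)cc(OCc2ccccc2)cc1OC
F2 | step 19 | [4-(benzyloxy)-2-methoxy-6-methylphenyl][4-methoxy-2,6-bis(methoxymethoxy)phenyl]methanone | COCOc1cc(OC)cc(OCOC)c1C(=O)c1c(C)cc(OCc2ccccc2)cc1OC
F3 | step 19 | [4-(benzyloxy)-2-methoxy-6-methylphenyl](2,6-dihydroxy-4-methoxyphenyl)methanone | COc1cc(O)c(C(=O)c2c(C)cc(OCc3ccccc3)cc2OC)c(O)c1
F4 | step 11 | tributyl(methoxyethynyl)stannane | CCCC[Sn](CCCC)(CCCC)C#COC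
F5 | step 21 | 1,3-bis(benzyloxy)-2-[Ar′CH(OH)]-4-(ArCH2)-5-methoxybenzene, racemic | OC(c1c(C)cc(OCc2ccccc2)cc1OC)c1c(OCc2ccccc2)cc(OC)c(Cc2c(OC)cc(OCc3ccccc3)c(C(=O)c3c(C)cc(OCc4ccccc4)cc3OCc3ccccc3)c2OCc2ccccc2)c1OCc1ccccc1
F6 | step 21 | [4-(benzyloxy)-2-methoxy-6-methylphenyl][3-(ArCH2)-2,6-bis(benzyloxy)-4-methoxyphenyl]methanone | O=C(c1c(C)cc(OCc2ccccc2)cc1OC)c1c(OCc2ccccc2)cc(OC)c(Cc2c(OC)cc(OCc3ccccc3)c(C(=O)c3c(C)cc(OCc4ccccc4)cc3OCc3ccccc3)c2OCc2ccccc2)c1OCc1ccccc1
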